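**Remark on labels.** C1–C10 in the text are the atom labels defined in the first section. Locants inside compound names are nomenclature locants.

## The problem

The target 27 is the isovanillate of a cis-fused hydroazulene diol. The labels are: C1 the methyl-bearing quaternary ring-fusion carbon, C2 and C3 the cyclopentane methylenes, C4 the isopropyl carbinol, C5 the ring-fusion CH, C6 the carbon carrying the ester oxygen, C7=C8 the ring alkene (methyl on C8), and C9 and C10 the methylenes leading back to C1.

The cyclopentane (C1–C5) and the cycloheptene (C1, C5–C10) share the C1–C5 bond. The C1 methyl, H5 and the isopropyl group lie on one face of the five-membered ring; the C4 hydroxyl, C6 and C10 lie on the other. At C6 the oxygen points to the side of C4, so H6 is cis to H5.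

C1 is quaternary and remote from any heteroatom, so it has to come from asymmetric catalysis. Once made it is a poor controller of C5, because its methyl group and its two-carbon arm are alike in size.

C5 is the pivot. It is acidic whenever C4 or C6 is a carbonyl, and it invites β-elimination or retro-aldol cleavage when one neighbour is a carbonyl and the other carries oxygen. Yet it is the centre that steers both C4 (a nucleophile adds to a C4 ketone anti to the C5 substituent) and C6 (a reagent reaches C6 past H5). It must therefore be fixed early and then kept away from base.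

The allylic aryl ester (ionizable, and unstable to hydrides and organometallics) and the free phenol will not survive the body of the synthesis, so the ester comes last.

The enabling feature is that C5 lies between C4 and C6. With C4 as a ketone and C6 as an ester it is a soft carbon nucleophile, and C1, three atoms away through C4–C3–C2, is the substituted end of an allyl unit C1–C10–C9. A palladium-catalysed 5-exo allylic alkylation can thus create C1 with a vinyl handle.

## Retrosynthesis

**Ester.** The acyl C–O bond of 27 is cut first, giving diol 21 and the silyl-protected acid 24 (one step from isovanillic acid 22). The alternative of carrying the aroyl group earlier fails, because every later step uses a hydride, an organometallic or a metal that ionizes allylic esters. In 21 only the secondary C6 hydroxyl can be acylated; the tertiary C4 hydroxyl needs no protection. The forward reaction must acylate a hindered allylic alcohol with retention and without acid.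

**C6.** The C6–H bond of 21 is cut to enone 20. A reagent approaches C6 from the side of H5, away from the quaternary C1. For a vinyl nucleophile adding to an aldehyde this gives the wrong carbinol; for hydride adding to the ring ketone it gives the right one. C6 is therefore passed through the ketone, and the configuration of the precursor alcohol 19 does not matter.

**Seven-membered ring.** The C7=C8 bond of 19 is cut by ring-closing metathesis to diene 18, and the C6–C7 bond of 18 to aldehyde 17 and a vinyl nucleophile. Against a ring closure at C8–C9 or C6–C7, this cut uses only one- and three-carbon reagents for the two alkene arms. Because the arms on C1 and C5 of 18 are cis, the ring can only close cis-fused. The bicycle is reduced to a cyclopentane with three stereocentres.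

**Isopropyl group.** The C4–isopropyl bond is cut from 17 (via 16 and 15) to ketone 14. The isopropyl nucleophile has to enter while C6 is not a carbonyl, so C6 is a silyl-protected primary alcohol at this point. Addition anti to the C5 arm puts the hydroxyl cis to C6. Doing this on the bicycle instead would need a second protecting group on a secondary allylic carbinol and would expose a β-silyloxy ketone whose leaving group is allylic.

**Side chain.** The C8–C9 bond of 14 is cut (via 13) to the vinyl compound 11: hydroboration at C9 and cross-coupling with an isopropenyl halide. It is placed before the oxidation to 14 because a borane would reduce the ketone.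

**C5.** No skeletal bond is cut between 11 and 8 (via 10 and 9); here the C5 problem is solved. The labile C5 of β-keto ester 8 is turned to use: hydrogenation under dynamic kinetic resolution reduces C4 and fixes C5 by catalyst control, giving hydroxy ester 9. The C4 carbinol is only a relay and is re-oxidized in 14. The neighbouring options are weaker. Substrate control fails because the two groups on C1 are alike. Equilibrating C5 later in a bicyclic β-silyloxy ketone risks elimination to a dienone and rests on an uncertain thermodynamic bias. The forward reaction must spare the vinyl group.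

**Key cut.** The C1–C5 bond of 8 is cut to the open-chain allylic carbonate 7. This removes the ring and the quaternary stereocentre in one step and leaves an achiral precursor. It asks the catalyst for enantioface selection on the allyl unit, for attack at the substituted terminus, and for C- over O-alkylation.

**Precursor.** The C2–C3 bond of 7 is cut to the dianion 6 of methyl acetoacetate 5 and the bromide 4. Bromide 4 comes from prenol 1 through carbonate 2 and the (E)-alcohol 3; the allylic oxidation that gives 3 fixes the alkene geometry that the key step needs.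

## Roads not taken

**Alternative 1:** The cut is C8–C9. The monocyclic (Z)-iodoalkene A2 would be hydroborated at its C1 vinyl group with 9-BBN-H, and PdCl2(dppf) with aqueous base would couple the alkylborane with the C8 iodide to give the bis-silyl ether A1.
- Merits: all four stereocentres and both oxygens are in place before the ring closes, the alkene position and geometry are fixed by the iodide, and no ruthenium carbene meets a free allylic alcohol. As a ring closure it is at least as good as metathesis.
- Weak points: A2 needs a stereodefined trisubstituted iodoalkene next to an allylic silyloxy stereocentre. C6 would have to be set on an open chain, where approach past H5 favours the wrong carbinol. The alternative says nothing about how the cyclopentane with C1, C5 and C4 is made, which is the hard part.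
- Comparison: the chosen plan sets against it a catalytic origin for C1, cheap alkene handles, and correction of C6 on the bicycle, where it is easiest.

**Alternative 2:** The cuts are C1–C5 and C1–C10. Rh2(OAc)4 would convert the α-diazo ketone A4 into a carbene that adds to the arene; opening of the norcaradiene gives the cycloheptatriene A3 (Buchner reaction).
- Merits: both rings and the quaternary carbon form in one step from a cresol-derived arene. In ring economy this is better than the chosen plan, which needs two ring-forming steps.
- Weak points: α-alkyl diazo ketones tend to undergo 1,2-hydride shift. The carbene must choose between two ortho bonds of the arene. C1 depends on diastereocontrol from a tertiary benzylic C4 centre that must itself be made enantioselectively. A3 then carries three ring alkenes and a C2 ketone: one alkene must be kept, two reduced (one of them creating H5 cis to the methyl), and the C2 carbonyl removed next to sensitive groups.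
- Comparison: faster to the skeleton, but the redox corrections afterwards are longer and less controlled. The chosen plan never has to tell three ring alkenes apart and sets H5 by catalyst control.

**Alternative 3:** The cuts are C1–C10 and C5–C6. The Grignard reagent A7 would add to enone A6 under a chiral N-heterocyclic carbene copper catalyst made from Cu(OTf)2, and the magnesium enolate would be trapped by aldehyde A8 to give A5.
- Merits: it is by far the shortest; A5 is one step from commercial materials and is already a metathesis substrate. In step count it clearly beats the chosen plan.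
- Weak points: forming a quaternary centre on a cyclopentenone is the hardest case of this conjugate addition. The aldol trap has no reason to place C6 cis to the new chain rather than cis to the methyl, and gives no control at C6. A5 is a β-hydroxy ketone with an acidic C5–H, formed and later handled under basic conditions, so retro-aldol, dehydration and epimerization all threaten.
- Comparison: the chosen plan sets against it a C5 fixed by catalyst-controlled reduction and, in 8, a β-keto ester that tolerates its own lability; the only ketone with oxygen on C6 (14) sees only a buffered oxidation and an organocerium reagent.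

Key step: step 5

**Assumption (step 5):** the ligand enantiomer is taken to be the one that delivers (2S)-8; the sense of induction at C1 is to be confirmed after step 6.

**Assumption (step 6):** (R)-BINAP is taken to give the same sense at the carbinol and ester carbons as it does with methyl 2-oxocyclopentanecarboxylate.

## Route

Step 1
Reactants: 1 3-methylbut-2-en-1-ol
Product: 2 methyl 3-methylbut-2-en-1-yl carbonate
Conditions: ClCO2Me, pyridine, CH2Cl2, 0 °C → rt
Reagents that add atoms: methyl chloroformate COC(=O)Cl
Why: Acylation of a primary allylic alcohol; the carbonate is the leaving group of the key step and, unlike an acetate, has no acidic hydrogens to trouble step 4.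

Step 2
Reactants: 2 methyl 3-methylbut-2-en-1-yl carbonate
Product: 3 (2E)-4-hydroxy-3-methylbut-2-en-1-yl methyl carbonate
Conditions: SeO2 (cat.), t-BuOOH, salicylic acid (cat.), CH2Cl2, rt
Reagents that add atoms: selenium dioxide O=[Se]=O (oxygen carrier); tert-butyl hydroperoxide CC(C)(C)OO (terminal oxidant)
Why: Selenium dioxide allylic oxidation (ene reaction, then 2,3-sigmatropic shift) attacks the methyl group trans to the chain at the more substituted alkene carbon, so the (E)-alcohol should form with the geometry the key step needs.

Step 3
Reactants: 3 (2E)-4-hydroxy-3-methylbut-2-en-1-yl methyl carbonate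
Product: 4 (2E)-4-bromo-3-methylbut-2-en-1-yl methyl carbonate
Conditions: CBr4, PPh3, CH2Cl2, 0 °C
Reagents that add atoms: carbon tetrabromide BrC(Br)(Br)Br
Why: Appel reaction of a primary allylic alcohol under neutral conditions; direct displacement at the primary carbon keeps the alkene position and geometry.

Step 4
Reactants: 5 methyl acetoacetate; 4 (2E)-4-bromo-3-methylbut-2-en-1-yl methyl carbonate
Product: 7 methyl (6E)-8-[(methoxycarbonyl)oxy]-6-methyl-3-oxooct-6-enoate, via acetoacetate dianion 6 (not isolated)
Conditions: NaH, THF, 0 °C; n-BuLi, 0 °C; then 4, −78 → 0 °C; aq. NH4Cl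
Reagents that add atoms: none
Why: γ-Alkylation of the acetoacetate dianion; the terminal carbanion is the more nucleophilic site and should displace the primary allylic bromide at low temperature faster than it attacks the carbonate, with the (E)-alkene untouched.

Step 5
Reactants: 7 methyl (6E)-8-[(methoxycarbonyl)oxy]-6-methyl-3-oxooct-6-enoate
Product: 8 methyl (1R,2S)-2-ethenyl-2-methyl-5-oxocyclopentane-1-carboxylate (the ester-bearing carbon, label C5, is labile and is drawn as in the target)
Conditions: Pd2(dba)3·CHCl3 (2.5 mol %), trans-N,N'-bis[2-(diphenylphosphino)benzoyl]cyclohexane-1,2-diamine (7.5 mol %, as the single enantiomer that gives the required C1 configuration), CH2Cl2 (0.02 M), 0 °C → rt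
Reagents that add atoms: none
Why: Zerovalent palladium ionizes the primary allylic carbonate; carbon dioxide is lost and the methoxide formed deprotonates the β-keto ester at C5, so no external base is needed. The stabilized enolate attacks the cationic allyl complex over C1–C10–C9 at the methyl-bearing terminus C1, on the face opposite to palladium, and forms the C1–C5 bond. This is the Tsuji–Trost allylic alkylation in its intramolecular enantioselective form; the closest known reaction type is the palladium-catalysed cyclization of β-keto esters carrying an allylic carbonate to 2-vinylcyclopentanones with chiral diphosphines. The cyclopentanone closes by 5-exo attack; 7-endo attack at the unsubstituted terminus C9 is slower, and O-alkylation to the isomeric alkylidene tetrahydrofuran is reversible under the catalyst and should drain to the ketone. The new stereocentre C1 is set by the ligand, which selects one face of the allyl unit; the two faces interconvert through the η1 form at the unsubstituted terminus C9 faster than the ring closes, which is why an achiral acyclic precursor can give one enantiomer. That equilibration does not exchange methyl and chain at C1, so the geometrically pure (E)-alkene secured in steps 2 to 4 is required. C5 forms as an equilibrating mixture with its epimer and the enol and is fixed only in step 6. The step needs enantioface selection, C- over O-alkylation and 5- over 7-ring closure; the tether length, the soft nucleophile and high dilution in a non-coordinating solvent should secure them.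

Step 6
Reactants: 8 methyl (1R,2S)-2-ethenyl-2-methyl-5-oxocyclopentane-1-carboxylate
Product: 9 methyl (1R,2S,5R)-2-ethenyl-5-hydroxy-2-methylcyclopentane-1-carboxylate
Conditions: H2 (10 atm), [RuCl(p-cymene)((R)-BINAP)]Cl (1 mol %), CH2Cl2–MeOH, 50 °C
Reagents that add atoms: none
Why: Noyori hydrogenation of a cyclic α-substituted β-keto ester under dynamic kinetic resolution: the C5 epimers interconvert through the enol faster than they are reduced, and the chelating catalyst delivers hydride to C4 from the ester face, so the trans hydroxy ester with the ester cis to the vinyl group should result. Isolated alkenes do not chelate this catalyst, so the vinyl group should survive, and any (2R)-8 left by step 5 becomes a separable diastereomer.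

Step 7
Reactants: 9 methyl (1R,2S,5R)-2-ethenyl-5-hydroxy-2-methylcyclopentane-1-carboxylate
Product: 10 (1R,2S,3S)-3-ethenyl-2-(hydroxymethyl)-3-methylcyclopentan-1-ol
Conditions: LiAlH4, THF, 0 °C; aq. NaOH work-up
Reagents that add atoms: none
Why: Hydride reduction of the ester to the primary alcohol; the hydroxyl is deprotonated first, which protects C5 from epimerization, and the alkene is inert.

Step 8
Reactants: 10 (1R,2S,3S)-3-ethenyl-2-(hydroxymethyl)-3-methylcyclopentan-1-ol
Product: 11 (1R,2S,3S)-2-({[tert-butyl(dimethyl)silyl]oxy}methyl)-3-ethenyl-3-methylcyclopentan-1-ol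
Conditions: TBSCl (1.05 equiv), imidazole, CH2Cl2, −20 → 0 °C
Reagents that add atoms: tert-butyldimethylsilyl chloride CC(C)(C)[Si](C)(C)Cl
Why: Silylation discriminates the primary hydroxyl from the hindered secondary one, leaving the C4 carbinol free for step 10.

Step 9
Reactants: 11 (1R,2S,3S)-2-({[tert-butyl(dimethyl)silyl]oxy}methyl)-3-ethenyl-3-methylcyclopentan-1-ol
Product: 13 (1R,2S,3R)-2-({[tert-butyl(dimethyl)silyl]oxy}methyl)-3-methyl-3-(3-methylbut-3-en-1-yl)cyclopentan-1-ol, via bis-borane adduct 12 (not isolated)
Conditions: 9-BBN-H (2.5 equiv), THF, 0 → 60 °C; then 2-bromopropene, PdCl2(dppf) (5 mol %), 3 M aq. K3PO4, DMF, 50 °C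
Reagents that add atoms: 2-bromopropene CC(Br)=C
Why: Hydroboration places boron on the terminal carbon C9 of the neopentylic vinyl group, and B-alkyl Suzuki–Miyaura coupling forms the C8–C9 bond. The free hydroxyl only consumes one equivalent of borane as a borinate, which the basic medium hydrolyses.

Step 10
Reactants: 13 (1R,2S,3R)-2-({[tert-butyl(dimethyl)silyl]oxy}methyl)-3-methyl-3-(3-methylbut-3-en-1-yl)cyclopentan-1-ol
Product: 14 (2S,3R)-2-({[tert-butyl(dimethyl)silyl]oxy}methyl)-3-methyl-3-(3-methylbut-3-en-1-yl)cyclopentan-1-one
Conditions: Dess–Martin periodinane, NaHCO3, CH2Cl2, 0 °C → rt; used without chromatography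
Reagents that add atoms: none
Why: Buffered Dess–Martin oxidation is neutral, so C5 should neither epimerize nor lose the β-silyloxy group; the relay carbinol at C4 has done its work.

Step 11
Reactants: 14 (2S,3R)-2-({[tert-butyl(dimethyl)silyl]oxy}methyl)-3-methyl-3-(3-methylbut-3-en-1-yl)cyclopentan-1-one
Product: 15 (1R,2S,3R)-2-({[tert-butyl(dimethyl)silyl]oxy}methyl)-3-methyl-3-(3-methylbut-3-en-1-yl)-1-(propan-2-yl)cyclopentan-1-ol
Conditions: i-PrMgCl, CeCl3 (anhydrous), THF, −78 → 0 °C; aq. NH4Cl
Reagents that add atoms: isopropylmagnesium chloride CC(C)[Mg]Cl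
Why: Organocerium addition to an enolizable ketone; the low basicity should suppress enolization, β-elimination and hydride transfer. The reagent should enter anti to the silyloxymethyl arm on C5, on the face that carries only the 1,3-related methyl group, so the hydroxyl ends cis to C6 (4R).

Step 12
Reactants: 15 (1R,2S,3R)-2-({[tert-butyl(dimethyl)silyl]oxy}methyl)-3-methyl-3-(3-methylbut-3-en-1-yl)-1-(propan-2-yl)cyclopentan-1-ol
Product: 16 (1R,2S,3R)-2-(hydroxymethyl)-3-methyl-3-(3-methylbut-3-en-1-yl)-1-(propan-2-yl)cyclopentan-1-ol
Conditions: TBAF, THF, 0 °C → rt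
Reagents that add atoms: none
Why: Fluoride cleavage of a primary silyl ether; nothing else in the molecule responds.

Step 13
Reactants: 16 (1R,2S,3R)-2-(hydroxymethyl)-3-methyl-3-(3-methylbut-3-en-1-yl)-1-(propan-2-yl)cyclopentan-1-ol
Product: 17 (1R,2R,5R)-2-hydroxy-5-methyl-5-(3-methylbut-3-en-1-yl)-2-(propan-2-yl)cyclopentane-1-carbaldehyde
Conditions: Dess–Martin periodinane, NaHCO3, CH2Cl2, 0 °C; used at once
Reagents that add atoms: none
Why: Dess–Martin oxidation of the primary alcohol; the tertiary hydroxyl cannot be oxidized, and the buffered neutral medium spares the aldol-type product. The formyl group sits trans to both isopropyl and methyl, which should also be the preferred arrangement at C5.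

Step 14
Reactants: 17 (1R,2R,5R)-2-hydroxy-5-methyl-5-(3-methylbut-3-en-1-yl)-2-(propan-2-yl)cyclopentane-1-carbaldehyde
Product: 18 (1R,2S,3R)-2-(1-hydroxyprop-2-en-1-yl)-3-methyl-3-(3-methylbut-3-en-1-yl)-1-(propan-2-yl)cyclopentan-1-ol (both epimers at the new carbinol carbon C6)
Conditions: CH2=CHMgBr (3 equiv), THF, −78 °C, aldehyde added to the reagent; aq. NH4Cl
Reagents that add atoms: vinylmagnesium bromide C=C[Mg]Br
Why: Grignard addition to the aldehyde after deprotonation of the tertiary hydroxyl; at −78 °C addition should outrun retro-aldol cleavage of the magnesium aldolate. Attack past H5 is expected to favour the 6S carbinol, which is of no consequence because C6 is re-oxidized in step 16.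

Step 15
Reactants: 18 (1R,2S,3R)-2-(1-hydroxyprop-2-en-1-yl)-3-methyl-3-(3-methylbut-3-en-1-yl)-1-(propan-2-yl)cyclopentan-1-ol
Product: 19 (3R,3aS,8aR)-6,8a-dimethyl-3-(propan-2-yl)-1,2,3,3a,4,7,8,8a-octahydroazulene-3,4-diol (both epimers at C4 of the name, label C6)
Conditions: second-generation Grubbs catalyst RuCl2(=CHPh)(H2IMes)(PCy3) (5 mol %), CH2Cl2 (5 mM), 40 °C
Reagents that add atoms: none
Why: Ring-closing metathesis of the vinyl carbinol with the 1,1-disubstituted alkene forms the trisubstituted C7=C8 bond and releases ethene; the two arms are cis on the cyclopentane, so only the cis-fused cycloheptene can form.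

Step 16
Reactants: 19 (3R,3aS,8aR)-6,8a-dimethyl-3-(propan-2-yl)-1,2,3,3a,4,7,8,8a-octahydroazulene-3,4-diol
Product: 20 (3R,3aR,8aR)-3-hydroxy-6,8a-dimethyl-3-(propan-2-yl)-2,3,3a,7,8,8a-hexahydroazulen-4(1H)-one
Conditions: Dess–Martin periodinane, NaHCO3, CH2Cl2, 0 °C; used without chromatography
Reagents that add atoms: none
Why: Dess–Martin oxidation converges both C6 epimers on one enone; the tertiary alcohol is inert, and the buffered medium should avoid dehydration of the β-hydroxy ketone.

Step 17
Reactants: 20 (3R,3aR,8aR)-3-hydroxy-6,8a-dimethyl-3-(propan-2-yl)-2,3,3a,7,8,8a-hexahydroazulen-4(1H)-one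
Product: 21 (3R,3aS,4R,8aR)-6,8a-dimethyl-3-(propan-2-yl)-1,2,3,3a,4,7,8,8a-octahydroazulene-3,4-diol
Conditions: NaBH4, CeCl3·7H2O, MeOH, −78 °C
Reagents that add atoms: none
Why: Luche reduction gives 1,2-reduction of the enone. With the carbonyl oxygen held syn to the C4 hydroxyl by hydrogen bonding or cerium chelation, H5 lies on one face of the carbonyl and the quaternary C1 with C10 on the other; hydride should enter past H5 and give the 6R carbinol with H6 cis to H5.

Step 18
Reactants: 22 3-hydroxy-4-methoxybenzoic acid (isovanillic acid)
Product: 24 3-{[tert-butyl(dimethyl)silyl]oxy}-4-methoxybenzoic acid, via bis-silyl derivative 23 (not isolated)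
Conditions: TBSCl (2.2 equiv), imidazole, DMF, rt; then AcOH–THF–H2O, rt
Reagents that add atoms: tert-butyldimethylsilyl chloride CC(C)(C)[Si](C)(C)Cl
Why: Both acidic hydroxyls are silylated and the much more labile silyl ester is then hydrolysed selectively, leaving the aryl silyl ether.

Step 19
Reactants: 21 (3R,3aS,4R,8aR)-6,8a-dimethyl-3-(propan-2-yl)-1,2,3,3a,4,7,8,8a-octahydroazulene-3,4-diol; 24 3-{[tert-butyl(dimethyl)silyl]oxy}-4-methoxybenzoic acid
Product: 26 (3R,3aS,4R,8aR)-3-hydroxy-6,8a-dimethyl-3-(propan-2-yl)-1,2,3,3a,4,7,8,8a-octahydroazulen-4-yl 3-{[tert-butyl(dimethyl)silyl]oxy}-4-methoxybenzoate, via mixed anhydride 25 (not isolated)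
Conditions: 2,4,6-trichlorobenzoyl chloride, Et3N, THF, rt; then 21, DMAP, toluene, rt → 40 °C
Reagents that add atoms: none
Why: Yamaguchi esterification: DMAP transfers the less hindered aroyl group of the mixed anhydride to the secondary allylic hydroxyl with retention at C6; the tertiary hydroxyl does not react and no acid is present to ionize the allylic system.

Step 20
Reactants: 26 (3R,3aS,4R,8aR)-3-hydroxy-6,8a-dimethyl-3-(propan-2-yl)-1,2,3,3a,4,7,8,8a-octahydroazulen-4-yl 3-{[tert-butyl(dimethyl)silyl]oxy}-4-methoxybenzoate
Product: 27 (3R,3aS,4R,8aR)-3-hydroxy-6,8a-dimethyl-3-(propan-2-yl)-1,2,3,3a,4,7,8,8a-octahydroazulen-4-yl 3-hydroxy-4-methoxybenzoate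
Conditions: TBAF, AcOH, THF, 0 °C
Reagents that add atoms: none
Why: Aryl silyl ethers are cleaved by fluoride at 0 °C; acetic acid buffers the phenoxide so the allylic ester is not attacked.

## Compound list

1 | 3-methylbut-2-en-1-ol | CC(C)=CCO | starting material
2 | methyl 3-methylbut-2-en-1-yl carbonate | COC(=O)OCC=C(C)C | intermediate
3 | (2E)-4-hydroxy-3-methylbut-2-en-1-yl methyl carbonate | COC(=O)OC/C=C(C)/CO | intermediate
4 | (2E)-4-bromo-3-methylbut-2-en-1-yl methyl carbonate | COC(=O)OC/C=C(C)/CBr | intermediate
5 | methyl acetoacetate | CC(=O)CC(=O)OC | starting material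
6 | lithium sodium dianion of methyl acetoacetate | [Li+].[Na+].COC(=O)[CH-]C(=O)[CH2-] | intermediate
7 | methyl (6E)-8-[(methoxycarbonyl)oxy]-6-methyl-3-oxooct-6-enoate | COC(=O)CC(=O)CC/C(C)=C/COC(=O)OC | intermediate
8 | methyl (1R,2S)-2-ethenyl-2-methyl-5-oxocyclopentane-1-carboxylate | COC(=O)[C@H]1C(=O)CC[C@@]1(C)C=C | intermediate
9 | methyl (1R,2S,5R)-2-ethenyl-5-hydroxy-2-methylcyclopentane-1-carboxylate | COC(=O)[C@H]1[C@H](O)CC[C@@]1(C)C=C | intermediate
10 | (1R,2S,3S)-3-ethenyl-2-(hydroxymethyl)-3-methylcyclopentan-1-ol | OC[C@H]1[C@H](O)CC[C@@]1(C)C=C | intermediate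
11 | (1R,2S,3S)-2-({[tert-butyl(dimethyl)silyl]oxy}methyl)-3-ethenyl-3-methylcyclopentan-1-ol | CC(C)(C)[Si](C)(C)OC[C@H]1[C@H](O)CC[C@@]1(C)C=C | intermediate
12 | bis-borane adduct of 11 (C9 borane and O-borinate of 9-borabicyclo[3.3.1]nonane) | CC(C)(C)[Si](C)(C)OC[C@H]1[C@H](OB2C3CCCC2CCC3)CC[C@@]1(C)CCB1C2CCCC1CCC2 | intermediate
13 | (1R,2S,3R)-2-({[tert-butyl(dimethyl)silyl]oxy}methyl)-3-methyl-3-(3-methylbut-3-en-1-yl)cyclopentan-1-ol | CC(C)(C)[Si](C)(C)OC[C@H]1[C@H](O)CC[C@@]1(C)CCC(C)=C | intermediate
14 | (2S,3R)-2-({[tert-butyl(dimethyl)silyl]oxy}methyl)-3-methyl-3-(3-methylbut-3-en-1-yl)cyclopentan-1-one | CC(C)(C)[Si](C)(C)OC[C@H]1C(=O)CC[C@@]1(C)CCC(C)=C | intermediate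
15 | (1R,2S,3R)-2-({[tert-butyl(dimethyl)silyl]oxy}methyl)-3-methyl-3-(3-methylbut-3-en-1-yl)-1-(propan-2-yl)cyclopentan-1-ol | CC(C)(C)[Si](C)(C)OC[C@H]1[C@](O)(C(C)C)CC[C@@]1(C)CCC(C)=C | intermediate
16 | (1R,2S,3R)-2-(hydroxymethyl)-3-methyl-3-(3-methylbut-3-en-1-yl)-1-(propan-2-yl)cyclopentan-1-ol | OC[C@H]1[C@](O)(C(C)C)CC[C@@]1(C)CCC(C)=C | intermediate
17 | (1R,2R,5R)-2-hydroxy-5-methyl-5-(3-methylbut-3-en-1-yl)-2-(propan-2-yl)cyclopentane-1-carbaldehyde | O=C[C@H]1[C@](O)(C(C)C)CC[C@@]1(C)CCC(C)=C | intermediate
18 | (1R,2S,3R)-2-(1-hydroxyprop-2-en-1-yl)-3-methyl-3-(3-methylbut-3-en-1-yl)-1-(propan-2-yl)cyclopentan-1-ol, both epimers at the side-chain carbinol | C=CC(O)[C@H]1[C@](O)(C(C)C)CC[C@@]1(C)CCC(C)=C | intermediate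
19 | (3R,3aS,8aR)-6,8a-dimethyl-3-(propan-2-yl)-1,2,3,3a,4,7,8,8a-octahydroazulene-3,4-diol, both epimers at C4 | OC1C=C(C)CC[C@]2(C)CC[C@@](O)(C(C)C)[C@H]12 | intermediate
20 | (3R,3aR,8aR)-3-hydroxy-6,8a-dimethyl-3-(propan-2-yl)-2,3,3a,7,8,8a-hexahydroazulen-4(1H)-one | O=C1C=C(C)CC[C@]2(C)CC[C@@](O)(C(C)C)[C@H]12 | intermediate
21 | (3R,3aS,4R,8aR)-6,8a-dimethyl-3-(propan-2-yl)-1,2,3,3a,4,7,8,8a-octahydroazulene-3,4-diol | O[C@@H]1C=C(C)CC[C@]2(C)CC[C@@](O)(C(C)C)[C@H]12 | intermediate
22 | 3-hydroxy-4-methoxybenzoic acid (isovanillic acid) | COc1ccc(C(=O)O)cc1O | starting material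
23 | tert-butyldimethylsilyl 3-{[tert-butyl(dimethyl)silyl]oxy}-4-methoxybenzoate | COc1ccc(C(=O)O[Si](C)(C)C(C)(C)C)cc1O[Si](C)(C)C(C)(C)C | intermediate
24 | 3-{[tert-butyl(dimethyl)silyl]oxy}-4-methoxybenzoic acid | COc1ccc(C(=O)O)cc1O[Si](C)(C)C(C)(C)C | intermediate
25 | 3-{[tert-butyl(dimethyl)silyl]oxy}-4-methoxybenzoic 2,4,6-trichlorobenzoic anhydride | COc1ccc(C(=O)OC(=O)c2c(Cl)cc(Cl)cc2Cl)cc1O[Si](C)(C)C(C)(C)C | intermediate
26 | (3R,3aS,4R,8aR)-3-hydroxy-6,8a-dimethyl-3-(propan-2-yl)-1,2,3,3a,4,7,8,8a-octahydroazulen-4-yl 3-{[tert-butyl(dimethyl)silyl]oxy}-4-methoxybenzoate | COc1ccc(C(=O)O[C@@H]2C=C(C)CC[C@]3(C)CC[C@@](O)(C(C)C)[C@H]23)cc1O[Si](C)(C)C(C)(C)C | intermediate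
27 | (3R,3aS,4R,8aR)-3-hydroxy-6,8a-dimethyl-3-(propan-2-yl)-1,2,3,3a,4,7,8,8a-octahydroazulen-4-yl 3-hydroxy-4-methoxybenzoate | COc1ccc(C(=O)O[C@@H]2C=C(C)CC[C@]3(C)CC[C@@](O)(C(C)C)[C@H]23)cc1O | target

## Step count and risks

Total step count: 20. Longest linear sequence: 19 steps (steps 1 to 17, 19 and 20); step 18 is a one-step side branch.

**Step 5 (key step).** Ring closure may outrun equilibration of the two allyl faces, or the ligand may discriminate them poorly at a terminus whose two substituents (methyl and a two-carbon chain) differ little; either lowers the enantiomeric purity at C1. Fallback, from 7 to 9: cyclization of 7 with the achiral catalyst Pd(PPh3)4 in THF gives racemic methyl 2-ethenyl-2-methyl-5-oxocyclopentane-1-carboxylate F1. The hydrogenation of step 6 then serves as a resolution: the (R)-BINAP catalyst fixes the carbinol and ester carbons in the same sense in both enantiomers, giving 9 together with its diastereomer methyl (1R,2R,5R)-2-ethenyl-5-hydroxy-2-methylcyclopentane-1-carboxylate F2. These differ in the position of the methyl group relative to the ester and are separated by chromatography. The route is rejoined at 9 at the cost of half the material.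

**Step 6.** Over-reduction of the vinyl group, or loss of catalyst control over the C5 epimers because of the adjacent quaternary carbon, would spoil the relay. Fallback, from 8 to 9: NaBH4 in methanol at −40 °C reduces 8 without stereocontrol, and NaOMe in methanol equilibrates the cis hydroxy esters to the two trans isomers, 9 and methyl (1S,2S,5S)-2-ethenyl-5-hydroxy-2-methylcyclopentane-1-carboxylate F3. These are separated by chromatography; F3 is oxidized back to 8 with Dess–Martin periodinane and recycled. The route is rejoined at 9.

**Step 14.** Retro-aldol opening or dehydration of the magnesium aldolate of 17 may compete with addition, since the tertiary alkoxide is formed before the carbon–carbon bond. Fallback, from 17 to 18: Nozaki–Hiyama–Kishi vinylation (vinyl bromide, CrCl2, NiCl2 (cat.), DMF, rt) is not basic, tolerates the free hydroxyl and reacts only with the aldehyde. It returns to the route at 18 and makes no new compound.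

**Step 15.** Ruthenium hydride species may isomerize the free vinyl carbinol to an ethyl ketone before the slow closure onto the 1,1-disubstituted alkene. Fallback, from 18 to 20: the order of steps 15 and 16 is exchanged. Dess–Martin oxidation of 18 gives the vinyl ketone 1-[(1R,2R,5R)-2-hydroxy-5-methyl-5-(3-methylbut-3-en-1-yl)-2-(propan-2-yl)cyclopentyl]prop-2-en-1-one F4, which cannot isomerize in this way. Enone metathesis with the second-generation Hoveyda–Grubbs catalyst RuCl2(=CH-C6H4-2-O-i-Pr)(H2IMes) in toluene at 80 °C gives 20 directly.

**Step 17.** Facial selectivity may be poor, or hydride may be delivered from the side of the C4 hydroxyl if the ring adopts the other conformer. Fallback, from 20 to 26: the epimeric diol (3R,3aS,4S,8aR)-6,8a-dimethyl-3-(propan-2-yl)-1,2,3,3a,4,7,8,8a-octahydroazulene-3,4-diol F5 is not discarded. Mitsunobu esterification with 24 (PPh3, diisopropyl azodicarboxylate, toluene) inverts C6 while forming the ester and rejoins the route at 26.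

## Further compounds

F1 | step 5 | methyl 2-ethenyl-2-methyl-5-oxocyclopentane-1-carboxylate (racemic) | COC(=O)C1C(=O)CCC1(C)C=C
F2 | step 5 | methyl (1R,2R,5R)-2-ethenyl-5-hydroxy-2-methylcyclopentane-1-carboxylate | COC(=O)[C@H]1[C@H](O)CC[C@]1(C)C=C
F3 | step 6 | methyl (1S,2S,5S)-2-ethenyl-5-hydroxy-2-methylcyclopentane-1-carboxylate | COC(=O)[C@@H]1[C@@H](O)CC[C@@]1(C)C=C
F0 | step 14 | none | none
F4 | step 15 | 1-[(1R,2R,5R)-2-hydroxy-5-methyl-5-(3-methylbut-3-en-1-yl)-2-(propan-2-yl)cyclopentyl]prop-2-en-1-one | C=CC(=O)[C@H]1[C@](O)(C(C)C)CC[C@@]1(C)CCC(C)=C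
F5 | step 17 | (3R,3aS,4S,8aR)-6,8a-dimethyl-3-(propan-2-yl)-1,2,3,3a,4,7,8,8a-octahydroazulene-3,4-diol | O[C@H]1C=C(C)CC[C@]2(C)CC[C@@](O)(C(C)C)[C@H]12
A1 | alternative 1 | tert-butyl{[(3R,3aS,4R,8aR)-6,8a-dimethyl-3-(propan-2-yl)-3-[(triethylsilyl)oxy]-1,2,3,3a,4,7,8,8a-octahydroazulen-4-yl]oxy}dimethylsilane | CC(C)(C)[Si](C)(C)O[C@@H]1C=C(C)CC[C@]2(C)CC[C@@](O[Si](CC)(CC)CC)(C(C)C)[C@H]12
A2 | alternative 1 | monocyclic (Z)-iodoalkene precursor of A1 (C1 vinyl and methyl, C4 triethylsilyl ether, C6 tert-butyldimethylsilyl ether, configuration as in A1) | CC(C)(C)[Si](C)(C)O[C@H](/C=C(/C)I)[C@H]1[C@](O[Si](CC)(CC)CC)(C(C)C)CC[C@@]1(C)C=C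
A3 | alternative 2 | 8a-methyl cycloheptatriene-fused cyclopentanone (C6 methyl enol ether, C4 trimethylsilyl ether, C2 ketone) | COC1=C2[C@](O[Si](C)(C)C)(C(C)C)CC(=O)[C@@]2(C)C=CC(C)=C1
A4 | alternative 2 | (5R)-2-diazo-5-(2-methoxy-4-methylphenyl)-6-methyl-5-[(trimethylsilyl)oxy]heptan-3-one | CC(=[N+]=[N-])C(=O)C[C@@](O[Si](C)(C)C)(C(C)C)c1ccc(C)cc1OC
A5 | alternative 3 | 2-(1-hydroxyprop-2-en-1-yl)-3-methyl-3-(3-methylbut-3-en-1-yl)cyclopentan-1-one, configuration at C1, C5 and C6 as in the target | C=C[C@@H](O)[C@H]1C(=O)CC[C@@]1(C)CCC(C)=C
A6 | alternative 3 | 3-methylcyclopent-2-en-1-one | CC1=CC(=O)CC1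
A7 | alternative 3 | (3-methylbut-3-en-1-yl)magnesium bromide | C=C(C)CC[Mg]Br
A8 | alternative 3 | prop-2-enal (acrolein) | C=CC=O
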